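**Retrosynthetic overview**
1. The target is an all-cis (all-equatorial) 2,4,6-trisubstituted oxane (ring C). Ring A (3-methoxy-4,5-dihydroxyphenyl) sits on C2 and ring B (4-hydroxyphenyl) ends the ethyl arm on C6. The C4 carbinol is traced back to a C4 ketone (axial hydride delivery) and the three phenols to TBS ethers.
2. Key disconnection: ring C is opened at C5–C6 and O1–C2 at once (retro oxa-Diels–Alder). This gives an achiral (E)-4-aryl-2-silyloxybuta-1,3-diene and an achiral 3-arylpropanal, and in the forward sense a chiral Lewis acid of trivalent chromium sets C2 and C6.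
3. Enabling feature: in ring C the C4 oxygen stands 1,3 to O1 and C2 is benzylic to the electron-rich ring A. C2–C3–C4(O)–C5 is therefore a masked styrenyl silyl dienol ether and O1–C6 a masked aldehyde C=O, with the polarity of the presumed biogenesis (aldol-type C5–C6 bond, oxa-conjugate O1–C2 bond).
4. The diene comes from 5-hydroxyvanillin by Wittig olefination and one triple silylation (two phenols plus the enol). The aldehyde comes from methyl 3-(4-hydroxyphenyl)propanoate by silylation and half-reduction.
5. Ring order: rings A and B are bought. Ring C is the only ring made, in the key step.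

Key step: step 5

Assumption: the (1R,2S)-aminoindanol-derived chromium catalyst is taken to expose the Re face of the bound aliphatic aldehyde, as it does with simpler 1-substituted dienes; its antipode is equally available and would be used if the sense proved opposite.

Step 1
Reactants: 1 3,4-dihydroxy-5-methoxybenzaldehyde (5-hydroxyvanillin); 2 1-(triphenyl-λ5-phosphanylidene)propan-2-one
Product: 3 (E)-4-(3,4-dihydroxy-5-methoxyphenyl)but-3-en-2-one
Conditions: THF, reflux, Ar
Reagents that add atoms: none
Why: Wittig olefination with a ketone-stabilised ylide is E-selective, and the ylide is too weakly basic to be consumed irreversibly by the phenols, so no protection is needed and no stereocentre is formed.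

Step 2
Reactants: 3 (E)-4-(3,4-dihydroxy-5-methoxyphenyl)but-3-en-2-one
Product: 4 (E)-1-[3,4-bis(tert-butyldimethylsilyloxy)-5-methoxyphenyl]-3-(tert-butyldimethylsilyloxy)buta-1,3-diene
Conditions: TBSOTf (3.5 equiv), Et3N (5 equiv), CH2Cl2, 0 °C to rt; pentane extraction, Et3N-deactivated silica
Reagents that add atoms: tert-butyldimethylsilyl trifluoromethanesulfonate (TBSOTf), CC(C)(C)[Si](C)(C)OS(=O)(=O)C(F)(F)F
Why: In this soft enolisation (silyl triflate and amine) the reagent silylates both phenols and the enone oxygen, and Et3N removes a proton from the only enolisable position (the methyl group), giving the 2-silyloxydiene with the E styrenyl bond untouched.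

Step 3
Reactants: 5 methyl 3-(4-hydroxyphenyl)propanoate
Product: 6 methyl 3-[4-(tert-butyldimethylsilyloxy)phenyl]propanoate
Conditions: TBSCl, imidazole, DMF, rt
Reagents that add atoms: tert-butyldimethylsilyl chloride (TBSCl), CC(C)(C)[Si](C)(C)Cl
Why: This is a standard imidazole-promoted O-silylation of a phenol, and the methyl ester is inert under these conditions.

Step 4
Reactants: 6 methyl 3-[4-(tert-butyldimethylsilyloxy)phenyl]propanoate
Product: 7 3-[4-(tert-butyldimethylsilyloxy)phenyl]propanal
Conditions: i-Bu2AlH (1.05 equiv), CH2Cl2, −78 °C; MeOH, then aq. potassium sodium tartrate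
Reagents that add atoms: none
Why: In this partial ester reduction the tetrahedral aluminium hemiacetal persists at −78 °C and collapses to the aldehyde only on quench, and the aryl silyl ether is not affected.

Step 5
Reactants: 4 (E)-1-[3,4-bis(tert-butyldimethylsilyloxy)-5-methoxyphenyl]-3-(tert-butyldimethylsilyloxy)buta-1,3-diene; 7 3-[4-(tert-butyldimethylsilyloxy)phenyl]propanal
Product: 9 (2S,6S)-2-[3,4-bis(tert-butyldimethylsilyloxy)-5-methoxyphenyl]-6-{2-[4-(tert-butyldimethylsilyloxy)phenyl]ethyl}oxan-4-one, via silyl enol ether cycloadduct 8 (not isolated)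
Conditions: CrCl(L*) (10 mol %), powdered 4 Å MS, minimal acetone, rt; then TFA, wet CH2Cl2, 0 °C [H2L* = (1R,2S)-1-{[3-(1-adamantyl)-2-hydroxy-5-methylbenzylidene]amino}indan-2-ol]
Reagents that add atoms: none
Why: The Lewis acid of trivalent chromium binds the aldehyde oxygen anti to the alkyl chain and the s-cis diene adds in a concerted but asynchronous [4+2] (oxa-Diels–Alder) reaction, in which the silyloxy-activated CH2 terminus bonds to the carbonyl carbon (C5–C6) and the carbonyl oxygen bonds to the aryl-bearing terminus (O1–C2), after which TFA protonates enol ether 8 at C3 and unmasks the C4 ketone. The closest known reaction type is the tridentate Schiff-base chromium-catalysed hetero-Diels–Alder reaction of 4-substituted 2-silyloxydienes with unactivated aliphatic aldehydes, and 4-aryl-2-silyloxydienes are established partners of aldehydes in other Lewis-acid-catalysed asymmetric variants. Ring C is closed by intermolecular [4+2] cycloaddition, and if a stepwise Mukaiyama aldol path intervenes the open δ-oxy enone should close during the TFA treatment by 6-endo-trig oxa-Michael addition to the same ketone. C6 is set by the catalyst, whose indane and adamantyl groups leave the Re face of the bound aldehyde open, and C2 is set relative to C6 by the endo transition state together with the E geometry of the diene (outside diene substituent and endo aldehyde substituent end up cis), the diequatorial cis isomer also being the thermodynamic one through reversible oxa-Michael addition. Regioselectivity is secured by matched polarity (nucleophilic CH2 terminus against a benzylic terminus stabilised by ring A), chemoselectivity over aldehyde self-aldolisation by the mild non-basic catalyst and the sieves, and selective cleavage of the enol silyl ether by the acid robustness of aryl TBS ethers.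

Step 6
Reactants: 9 (2S,6S)-2-[3,4-bis(tert-butyldimethylsilyloxy)-5-methoxyphenyl]-6-{2-[4-(tert-butyldimethylsilyloxy)phenyl]ethyl}oxan-4-one
Product: 10 (2S,4R,6S)-2-[3,4-bis(tert-butyldimethylsilyloxy)-5-methoxyphenyl]-6-{2-[4-(tert-butyldimethylsilyloxy)phenyl]ethyl}oxan-4-ol
Conditions: NaBH4, MeOH/THF, −78 to −40 °C
Reagents that add atoms: none
Why: In this substrate-controlled ketone reduction the chair carries both C2 and C6 substituents equatorial, so the small hydride should attack axially (torsional control) and place the new hydroxyl equatorial, which is the (4R) all-cis arrangement.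

Step 7
Reactants: 10 (2S,4R,6S)-2-[3,4-bis(tert-butyldimethylsilyloxy)-5-methoxyphenyl]-6-{2-[4-(tert-butyldimethylsilyloxy)phenyl]ethyl}oxan-4-ol
Product: 11 (2S,4R,6S)-2-(3,4-dihydroxy-5-methoxyphenyl)-6-[2-(4-hydroxyphenyl)ethyl]oxan-4-ol (target)
Conditions: Et3N·3HF, THF, rt, Ar
Reagents that add atoms: none
Why: Fluoride-mediated desilylation is driven by Si–F bond formation, and the mildly acidic amine–HF reagent keeps the phenols protonated, so neither catechol autoxidation nor para-quinone-methide opening of the benzylic C2–O1 bond should be triggered and no stereocentre is touched.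

**Compound list**
1 | 3,4-dihydroxy-5-methoxybenzaldehyde (5-hydroxyvanillin) | COc1cc(C=O)cc(O)c1O | starting material
2 | 1-(triphenyl-λ5-phosphanylidene)propan-2-one | CC(=O)C=P(c1ccccc1)(c1ccccc1)c1ccccc1 | starting material
3 | (E)-4-(3,4-dihydroxy-5-methoxyphenyl)but-3-en-2-one | COc1cc(/C=C/C(C)=O)cc(O)c1O | intermediate
4 | (E)-1-[3,4-bis(tert-butyldimethylsilyloxy)-5-methoxyphenyl]-3-(tert-butyldimethylsilyloxy)buta-1,3-diene | COc1cc(/C=C/C(=C)O[Si](C)(C)C(C)(C)C)cc(O[Si](C)(C)C(C)(C)C)c1O[Si](C)(C)C(C)(C)C | intermediate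
5 | methyl 3-(4-hydroxyphenyl)propanoate | COC(=O)CCc1ccc(O)cc1 | starting material
6 | methyl 3-[4-(tert-butyldimethylsilyloxy)phenyl]propanoate | COC(=O)CCc1ccc(O[Si](C)(C)C(C)(C)C)cc1 | intermediate
7 | 3-[4-(tert-butyldimethylsilyloxy)phenyl]propanal | O=CCCc1ccc(O[Si](C)(C)C(C)(C)C)cc1 | intermediate
8 | (2S,6S)-6-[3,4-bis(tert-butyldimethylsilyloxy)-5-methoxyphenyl]-4-(tert-butyldimethylsilyloxy)-2-{2-[4-(tert-butyldimethylsilyloxy)phenyl]ethyl}-3,6-dihydro-2H-pyran | COc1cc([C@@H]2C=C(O[Si](C)(C)C(C)(C)C)C[C@H](CCc3ccc(O[Si](C)(C)C(C)(C)C)cc3)O2)cc(O[Si](C)(C)C(C)(C)C)c1O[Si](C)(C)C(C)(C)C | intermediate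
9 | (2S,6S)-2-[3,4-bis(tert-butyldimethylsilyloxy)-5-methoxyphenyl]-6-{2-[4-(tert-butyldimethylsilyloxy)phenyl]ethyl}oxan-4-one | COc1cc([C@@H]2CC(=O)C[C@H](CCc3ccc(O[Si](C)(C)C(C)(C)C)cc3)O2)cc(O[Si](C)(C)C(C)(C)C)c1O[Si](C)(C)C(C)(C)C | intermediate
10 | (2S,4R,6S)-2-[3,4-bis(tert-butyldimethylsilyloxy)-5-methoxyphenyl]-6-{2-[4-(tert-butyldimethylsilyloxy)phenyl]ethyl}oxan-4-ol | COc1cc([C@@H]2C[C@H](O)C[C@H](CCc3ccc(O[Si](C)(C)C(C)(C)C)cc3)O2)cc(O[Si](C)(C)C(C)(C)C)c1O[Si](C)(C)C(C)(C)C | intermediate
11 | (2S,4R,6S)-2-(3,4-dihydroxy-5-methoxyphenyl)-6-[2-(4-hydroxyphenyl)ethyl]oxan-4-ol | COc1cc([C@@H]2C[C@H](O)C[C@H](CCc3ccc(O)cc3)O2)cc(O)c1O | target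

**Totals**
Total step count: 7.
Longest linear sequence: 5 steps (1, 2, 5, 6, 7). The aldehyde branch (3, 4, 5, 6, 7) is equally long.

**Steps most likely to fail**

Step 5. The conjugated, heavily silylated diene may cycloadd slowly, so that hydrolysis of the dienol ether and self-condensation of the aldehyde compete, or enantiofacial and endo control may be insufficient. The fallback replaces the cycloaddition by a Prins cyclisation on a preformed carbinol stereocentre. It sets out from 7 and 1 and comes back at 10.
- Aldehyde 7 is allylated with the B-allyldiisopinocampheylborane made from (+)-Ipc2BOMe and allylMgBr (Et2O, −78 °C; H2O2, pH 7 buffer) to give (S)-1-[4-(tert-butyldimethylsilyloxy)phenyl]hex-5-en-3-ol F1.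
- Aldehyde 1 is silylated (TBSCl, imidazole, DMF) to 3,4-bis(tert-butyldimethylsilyloxy)-5-methoxybenzaldehyde F2.
- F1 and F2 are combined in TFA/CH2Cl2 at 0 °C. The E-oxocarbenium ion should cyclise through a chair with all substituents equatorial and be captured equatorially, giving (2S,4R,6S)-2-[3,4-bis(tert-butyldimethylsilyloxy)-5-methoxyphenyl]-6-{2-[4-(tert-butyldimethylsilyloxy)phenyl]ethyl}oxan-4-yl trifluoroacetate F3.
- Mild methanolysis (Et3N, MeOH) then leads to 10.

Step 2. Silylation of the hindered 4-hydroxyl between two ortho substituents may stay incomplete, and traces of acid may hydrolyse or oligomerise the electron-rich dienol ether during isolation. The fallback separates the two tasks and switches to a preformed enolate. It sets out from 3 and comes back at 4.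
- The phenols are silylated first (TBSCl, imidazole, DMF) to the stable, purifiable (E)-4-[3,4-bis(tert-butyldimethylsilyloxy)-5-methoxyphenyl]but-3-en-2-one F4.
- F4 is deprotonated with LiN(SiMe3)2 (THF, −78 °C), and the lithium dienolate is trapped on oxygen with TBSCl/DMPU under strictly basic conditions to give 4.

Step 6. Facial selectivity of hydride delivery may be poor (competing equatorial attack), or base-induced retro-oxa-Michael opening may occur during the reduction. The fallback aims deliberately at the opposite face and then inverts. It sets out from 9 and comes back at 10.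
- LiBH(s-Bu)3 (THF, −78 °C; H2O2, pH 7 buffer) should attack equatorially to give the axial alcohol (2S,4S,6S)-2-[3,4-bis(tert-butyldimethylsilyloxy)-5-methoxyphenyl]-6-{2-[4-(tert-butyldimethylsilyloxy)phenyl]ethyl}oxan-4-ol F5.
- Mitsunobu inversion (PhCO2H, PPh3, DIAD, toluene, 0 °C to rt) gives (2S,4R,6S)-2-[3,4-bis(tert-butyldimethylsilyloxy)-5-methoxyphenyl]-6-{2-[4-(tert-butyldimethylsilyloxy)phenyl]ethyl}oxan-4-yl benzoate F6.
- Reductive ester cleavage with i-Bu2AlH (CH2Cl2, −78 °C), which spares the aryl silyl ethers, gives 10.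

**Further compounds**
F1 | step 5 | (S)-1-[4-(tert-butyldimethylsilyloxy)phenyl]hex-5-en-3-ol | C=CC[C@@H](O)CCc1ccc(O[Si](C)(C)C(C)(C)C)cc1
F2 | step 5 | 3,4-bis(tert-butyldimethylsilyloxy)-5-methoxybenzaldehyde | COc1cc(C=O)cc(O[Si](C)(C)C(C)(C)C)c1O[Si](C)(C)C(C)(C)C
F3 | step 5 | (2S,4R,6S)-2-[3,4-bis(tert-butyldimethylsilyloxy)-5-methoxyphenyl]-6-{2-[4-(tert-butyldimethylsilyloxy)phenyl]ethyl}oxan-4-yl trifluoroacetate | COc1cc([C@@H]2C[C@H](OC(=O)C(F)(F)F)C[C@H](CCc3ccc(O[Si](C)(C)C(C)(C)C)cc3)O2)cc(O[Si](C)(C)C(C)(C)C)c1O[Si](C)(C)C(C)(C)C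
F4 | step 2 | (E)-4-[3,4-bis(tert-butyldimethylsilyloxy)-5-methoxyphenyl]but-3-en-2-one | COc1cc(/C=C/C(C)=O)cc(O[Si](C)(C)C(C)(C)C)c1O[Si](C)(C)C(C)(C)C
F5 | step 6 | (2S,4S,6S)-2-[3,4-bis(tert-butyldimethylsilyloxy)-5-methoxyphenyl]-6-{2-[4-(tert-butyldimethylsilyloxy)phenyl]ethyl}oxan-4-ol | COc1cc([C@@H]2C[C@@H](O)C[C@H](CCc3ccc(O[Si](C)(C)C(C)(C)C)cc3)O2)cc(O[Si](C)(C)C(C)(C)C)c1O[Si](C)(C)C(C)(C)C
F6 | step 6 | (2S,4R,6S)-2-[3,4-bis(tert-butyldimethylsilyloxy)-5-methoxyphenyl]-6-{2-[4-(tert-butyldimethylsilyloxy)phenyl]ethyl}oxan-4-yl benzoate | COc1cc([C@@H]2C[C@H](OC(=O)c4ccccc4)C[C@H](CCc3ccc(O[Si](C)(C)C(C)(C)C)cc3)O2)cc(O[Si](C)(C)C(C)(C)C)c1O[Si](C)(C)C(C)(C)C
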